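The route rests on opening the oxolane between its ring oxygen and the pentyl-bearing carbon C6 (chain numbering, C1 = pentyl terminus). The cis pair C6-pentyl/C7-hydroxyl and the 1,3-syn oxygens on C7 and C9 of this ring are the imprint of a cis-oxirane opened from the rear by the C9 oxygen. The precursor is thus an acyclic (Z)-homoallylic alcohol that already carries the laurate on C10 and the C18=C19 vinyl group. In one flask the vanadium-bound C9 hydroxyl directs epoxidation to C6=C7 only, then closes the ring. Two stereocentres, the ether bond and the free C7 hydroxyl arise together, and the product is the target.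

Key step: step 5

Remark on locants: C1–C5 = pentyl, C6 and C9 = ring carbons next to oxygen, C7 = ring carbinol, C8 = ring CH2, C10 = ester carbinol, C18=C19 = vinyl. The target is 6S,7S,9R,10R.
Assumption: the facial sense of the R prolinol catalyst and of (R)-TRIP is taken from their behaviour with simple linear aldehydes. Both antipodes of each are commercial, so a reversed sense would be met by exchanging the antipode.

Step 1
Reactants: 1 undec-10-enal; 2 dilauroyl peroxide
Product: 3 (2R)-1-oxoundec-10-en-2-yl dodecanoate
Conditions: (R)-α,α-diphenylprolinol TMS ether (10 mol %), hydroquinone (10 mol %), THF, 0 °C to rt; cold NaHCO3 wash, used without delay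
Reagents that add atoms: none
Why: Enamine-catalysed asymmetric α-acyloxylation of an aldehyde with a diacyl peroxide, a reaction type established with dibenzoyl peroxide, in which the E-enamine attacks the O–O bond on the face left open by the diphenyl(silyloxy)methyl group, so that the R catalyst should set C10 as R, while the isolated vinyl group is inert and hydroquinone suppresses radical decomposition of 2.

Step 2
Reactants: 4 hexan-1-ol
Product: 5 hexyl N,N-diisopropylcarbamate
Conditions: i-Pr2NCOCl, Et3N, CH2Cl2, reflux
Reagents that add atoms: N,N-diisopropylcarbamoyl chloride CC(C)N(C(C)C)C(=O)Cl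
Why: Plain O-carbamoylation of a primary alcohol (nucleophilic acyl substitution) that installs the directing and leaving group for the next step; no stereocentre is formed.

Step 3
Reactants: 5 hexyl N,N-diisopropylcarbamate; 6 4,4,5,5-tetramethyl-2-vinyl-1,3,2-dioxaborolane
Product: 9 (R)-4,4,5,5-tetramethyl-2-(oct-1-en-3-yl)-1,3,2-dioxaborolane, via lithiated carbamate 7 (not isolated), via boronate complex 8 (not isolated)
Conditions: s-BuLi, (−)-sparteine, Et2O, −78 °C; 6, −78 °C; MgBr2·OEt2, reflux; NH4Cl quench
Reagents that add atoms: none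
Why: Hoppe sparteine-mediated deprotonation followed by lithiation–borylation (Matteson-type 1,2-metallate rearrangement): (−)-sparteine removes the pro-S hydrogen, 6 is captured with retention, and the vinyl group migrates antiperiplanar to the departing carbamate with inversion, which should give the R allylic boronate.

Step 4
Reactants: 3 (2R)-1-oxoundec-10-en-2-yl dodecanoate; 9 (R)-4,4,5,5-tetramethyl-2-(oct-1-en-3-yl)-1,3,2-dioxaborolane
Product: 11 (6Z,9R,10R)-9-hydroxynonadeca-6,18-dien-10-yl dodecanoate, via pinacol borate 10 (not isolated)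
Conditions: (R)-TRIP (5 mol %), 4 Å MS, toluene, −40 to −20 °C; pH 7 buffer
Reagents that add atoms: none
Why: Chiral phosphoric acid-catalysed allylboration with an α-substituted allylboronate through a closed chair in which the pentyl group stands axial to avoid the pinacol methyls, so that the R boron-bearing centre is relayed to the Re face of 3 to set C9 as R and C6=C7 as Z; boronate chirality and catalyst act in the same sense and must override the modest anti (Felkin/Cornforth) bias of 3, and the non-basic medium keeps the laurate on O10.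

Step 5
Reactants: 11 (6Z,9R,10R)-9-hydroxynonadeca-6,18-dien-10-yl dodecanoate
Product: 13 (1R)-1-[(2R,4S,5S)-4-hydroxy-5-pentyloxolan-2-yl]dec-9-en-1-yl dodecanoate (target), via epoxy alcohol 12 (not isolated)
Conditions: VO(acac)2 (5 mol %), t-BuOOH (decane), CH2Cl2, 0 °C to rt; then CSA (10 mol %), rt
Reagents that add atoms: tert-butyl hydroperoxide CC(C)(C)OO
Why: Hydroxyl-directed vanadium(V)/alkyl hydroperoxide epoxidation of a homoallylic alcohol followed by acid-promoted intramolecular opening of the resulting 3,4-epoxy alcohol, both known reaction types run in one flask. The C9 alkoxide binds vanadium and the peroxide oxygen is passed to C6=C7 through a chair-like transition state in which the C10 branch is equatorial and allylic 1,3-strain of the Z-alkene fixes the C8–C7 rotamer, so the oxirane oxygen should arrive 1,3-syn to the C9 oxygen and give the (6R,7S)-cis-oxirane 12. The oxirane forms by syn oxygen transfer (a [2+1] closure), and the oxolane closes when the C9 hydroxyl attacks C6 from the rear in the 5-endo mode with respect to the oxirane, the 4-exo alternative at C7 leading only to a strained oxetane. C7 is thus controlled by the C9 stereocentre through the vanadate chair, and C6 by the alkene geometry plus inversion, which places pentyl and hydroxyl cis and pentyl and the C9 side chain trans. Chemoselectivity comes from the tether, since the unactivated C18=C19 vinyl group cannot reach the metal-bound peroxide and is not epoxidised by this reagent. Selectivity among the oxygen nucleophiles comes from the laurate, which blocks the C10 oxygen that would otherwise close a 5-exo ring at C7.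

Compound list
1 | undec-10-enal | C=CCCCCCCCCC=O | starting material
2 | dilauroyl peroxide | CCCCCCCCCCCC(=O)OOC(=O)CCCCCCCCCCC | starting material
3 | (2R)-1-oxoundec-10-en-2-yl dodecanoate | C=CCCCCCCC[C@@H](OC(=O)CCCCCCCCCCC)C=O | intermediate
4 | hexan-1-ol | CCCCCCO | starting material
5 | hexyl N,N-diisopropylcarbamate | CCCCCCOC(=O)N(C(C)C)C(C)C | intermediate
6 | 4,4,5,5-tetramethyl-2-vinyl-1,3,2-dioxaborolane | C=CB1OC(C)(C)C(C)(C)O1 | starting material
7 | (S)-1-lithiohexyl N,N-diisopropylcarbamate (sparteine complex) | [Li][C@@H](CCCCC)OC(=O)N(C(C)C)C(C)C | intermediate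
8 | lithium (S)-[1-(diisopropylcarbamoyloxy)hexyl](vinyl)pinacolatoborate | C=C[B-]1(OC(C)(C)C(C)(C)O1)[C@@H](CCCCC)OC(=O)N(C(C)C)C(C)C.[Li+] | intermediate
9 | (R)-4,4,5,5-tetramethyl-2-(oct-1-en-3-yl)-1,3,2-dioxaborolane | C=C[C@@H](CCCCC)B1OC(C)(C)C(C)(C)O1 | intermediate
10 | O9-pinacol borate of 11 | C=CCCCCCCC[C@@H](OC(=O)CCCCCCCCCCC)[C@H](OB1OC(C)(C)C(C)(C)O1)C/C=C\CCCCC | intermediate
11 | (6Z,9R,10R)-9-hydroxynonadeca-6,18-dien-10-yl dodecanoate | C=CCCCCCCC[C@@H](OC(=O)CCCCCCCCCCC)[C@H](O)C/C=C\CCCCC | intermediate
12 | (6R,7S,9R,10R)-6,7-epoxy-9-hydroxynonadec-18-en-10-yl dodecanoate | C=CCCCCCCC[C@@H](OC(=O)CCCCCCCCCCC)[C@H](O)C[C@@H]1O[C@@H]1CCCCC | intermediate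
13 | (1R)-1-[(2R,4S,5S)-4-hydroxy-5-pentyloxolan-2-yl]dec-9-en-1-yl dodecanoate | C=CCCCCCCC[C@@H](OC(=O)CCCCCCCCCCC)[C@H]1C[C@H](O)[C@H](CCCCC)O1 | target

Total step count: 5. Longest linear sequence: 4 steps (4 → 5 → 9 → 11 → 13).

Steps most likely to fail

Step 5. Three things may go wrong: incomplete facial discrimination in the oxygen transfer, a sluggish endo opening, or a shift of the acyl group from O10 to O9 under acid before the ring closes. The fallback makes the same C6–O bond by displacement of chloride instead of epoxide opening. C6 is then set by catalysis, and C7 and C9 are relayed from it. It sets out from 3 and comes back at 13.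
- Addition of MeTi(Oi-Pr)3 to 3 should give (3R)-2-hydroxydodec-11-en-3-yl dodecanoate F1 (both C2 epimers serve).
- Dess–Martin oxidation should give (3R)-2-oxododec-11-en-3-yl dodecanoate F2.
- Commercial heptanal is chlorinated under enamine catalysis (NCS, the catalyst antipode that delivers R) to (R)-2-chloroheptanal F3.
- Enolisation of F2 on the methyl side with c-Hex2BCl/Et3N and aldol addition to F3 should give the anti chlorohydrin (6R,7S,10R)-6-chloro-7-hydroxy-9-oxononadec-18-en-10-yl dodecanoate F4 under Cornforth/polar Felkin control.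
- Narasaka–Prasad reduction (Et2BOMe, NaBH4, −78 °C) should give the 1,3-syn diol (6R,7S,9R,10R)-6-chloro-7,9-dihydroxynonadec-18-en-10-yl dodecanoate F5.
- AgOTf/Ag2O in THF should close the ring by 5-exo-tet displacement with inversion at C6 to give 13.

Step 4. The Z/E selectivity and the control at C9 may erode, because the anti preference of the aldehyde opposes reagent and catalyst. The fallback takes the alkene geometry from an alkyne instead of from the chair. It sets out from 3 and comes back at 11.
- Commercial oct-2-yn-1-ol is converted with ClCO2Me/pyridine into methyl oct-2-yn-1-yl carbonate F6.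
- Copper(I)-catalysed SN2' borylation (B2pin2, CuOt-Bu, Xantphos) should give 4,4,5,5-tetramethyl-2-(octa-1,2-dien-3-yl)-1,3,2-dioxaborolane F7.
- (R)-TRIP-catalysed propargylation of 3 with F7 should give (9R,10R)-9-hydroxynonadec-18-en-6-yn-10-yl dodecanoate F8.
- Lindlar semihydrogenation (quinoline, one equivalent of H2, monitored so that the vinyl group is spared) should give 11.

Step 1. Attack of the enamine on the less electrophilic aliphatic peroxide may be slow. The catalyst may be consumed by N-acyloxylation, the peroxide may decompose by a radical path, and the product may racemise on handling. The fallback introduces the oxygen first and acylates it later. It sets out from 1 and comes back at 3.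
- L-Proline-catalysed α-aminoxylation with nitrosobenzene and in situ NaBH4 reduction should give (R)-2-(anilinooxy)undec-10-en-1-ol F9.
- Zn/AcOH should cleave the N–O bond to (R)-undec-10-ene-1,2-diol F10.
- TBSCl/imidazole should silylate the primary hydroxyl to (R)-1-(tert-butyldimethylsilyloxy)undec-10-en-2-ol F11.
- Steglich esterification with dodecanoic acid should give (R)-1-(tert-butyldimethylsilyloxy)undec-10-en-2-yl dodecanoate F12.
- HF·pyridine should give (R)-1-hydroxyundec-10-en-2-yl dodecanoate F13.
- F13 is oxidised at once with Dess–Martin periodinane to 3.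

Further compounds
F1 | step 5 | (3R)-2-hydroxydodec-11-en-3-yl dodecanoate | C=CCCCCCCC[C@@H](OC(=O)CCCCCCCCCCC)C(C)O
F2 | step 5 | (3R)-2-oxododec-11-en-3-yl dodecanoate | C=CCCCCCCC[C@@H](OC(=O)CCCCCCCCCCC)C(C)=O
F3 | step 5 | (R)-2-chloroheptanal | CCCCC[C@@H](Cl)C=O
F4 | step 5 | (6R,7S,10R)-6-chloro-7-hydroxy-9-oxononadec-18-en-10-yl dodecanoate | C=CCCCCCCC[C@@H](OC(=O)CCCCCCCCCCC)C(=O)C[C@H](O)[C@H](Cl)CCCCC
F5 | step 5 | (6R,7S,9R,10R)-6-chloro-7,9-dihydroxynonadec-18-en-10-yl dodecanoate | C=CCCCCCCC[C@@H](OC(=O)CCCCCCCCCCC)[C@H](O)C[C@H](O)[C@H](Cl)CCCCC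
F6 | step 4 | methyl oct-2-yn-1-yl carbonate | CCCCCC#CCOC(=O)OC
F7 | step 4 | 4,4,5,5-tetramethyl-2-(octa-1,2-dien-3-yl)-1,3,2-dioxaborolane | C=C=C(CCCCC)B1OC(C)(C)C(C)(C)O1
F8 | step 4 | (9R,10R)-9-hydroxynonadec-18-en-6-yn-10-yl dodecanoate | C=CCCCCCCC[C@@H](OC(=O)CCCCCCCCCCC)[C@H](O)CC#CCCCCC
F9 | step 1 | (R)-2-(anilinooxy)undec-10-en-1-ol | C=CCCCCCCC[C@@H](ONc1ccccc1)CO
F10 | step 1 | (R)-undec-10-ene-1,2-diol | C=CCCCCCCC[C@@H](O)CO
F11 | step 1 | (R)-1-(tert-butyldimethylsilyloxy)undec-10-en-2-ol | C=CCCCCCCC[C@@H](O)CO[Si](C)(C)C(C)(C)C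
F12 | step 1 | (R)-1-(tert-butyldimethylsilyloxy)undec-10-en-2-yl dodecanoate | C=CCCCCCCC[C@@H](OC(=O)CCCCCCCCCCC)CO[Si](C)(C)C(C)(C)C
F13 | step 1 | (R)-1-hydroxyundec-10-en-2-yl dodecanoate | C=CCCCCCCC[C@@H](OC(=O)CCCCCCCCCCC)CO
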